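Ring A is disconnected at C3–C4 and at the C5–O bond. The contiguous triad C3–O, C4=C15, C5–OOH of ring A is read as the trace of a C5=C4=C15 allene whose central carbon C4 has attacked a C3 aldehyde, the resulting C5/C15 allyl cation being quenched by hydrogen peroxide at tertiary C5. One operation thus closes ring A, forms C3–C4 and C5–O and sets C3 and C5 under control of the 10β-methyl. The precursor is a ring B allene aldehyde, methyl 2-[(1R,4S)-4-methyl-4-(3-oxopropyl)-3-vinylidenecyclohexyl]acrylate, made from (R)-carvone with C7 and C10 in place.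

Key step: step 13

Assumption: atoms carry eudesmane numbers throughout (C3 carbinol, C4 with its C15 methylene, C5 peroxy carbon, C7 acrylate-bearing, C10 quaternary), and the C5-epimeric ethynyl carbinols of steps 4 to 9 are carried as a mixture because C5 becomes trigonal in step 10.

Step 1
Reactants: 1 (R)-(−)-carvone
Product: 2 (5R)-2-methyl-5-(prop-1-en-2-yl)cyclohexan-1-one (dihydrocarvone, C2 epimers)
Conditions: LiBH(s-Bu)3, THF, −78 °C; aq. NH4Cl
Reagents that add atoms: none
Why: Conjugate hydride reduction of the β-unsubstituted enone by the hindered borohydride should spare the isolated isopropenyl group and leave C7 untouched, while the mixed C2 centre is erased in the next two steps.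

Step 2
Reactants: 2 dihydrocarvone; 3 (R)-(+)-1-phenylethylamine
Product: 4 N-[(1R)-1-phenylethyl] imine of (5R)-2-methyl-5-(prop-1-en-2-yl)cyclohexan-1-one
Conditions: TsOH·H2O (cat.), PhMe, reflux, Dean–Stark
Reagents that add atoms: (R)-1-phenylethylamine (3), C[C@@H](N)c1ccccc1
Why: Acid-catalysed imine condensation with azeotropic removal of water should give the imine, which equilibrates with the more substituted secondary enamine needed in step 3.

Step 3
Reactants: 4 chiral imine; 5 methyl acrylate
Product: 7 methyl 3-[(1S,4R)-1-methyl-2-oxo-4-(prop-1-en-2-yl)cyclohexyl]propanoate, via adduct imine 6 (not isolated)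
Conditions: methyl acrylate, THF, 40 °C; then 20% aq. AcOH, rt
Reagents that add atoms: methyl acrylate (5), C=CC(=O)OC; water, O
Why: Auxiliary-controlled Michael addition of the secondary enamine tautomer through a compact aza-ene-like transition state should place the acrylate on the face anti to the phenyl group of the (R)-amine, which is the α face anti to the C7 isopropenyl group and sets C10 as S, and hydrolysis then returns the auxiliary.

Step 4
Reactants: 7 keto ester; 8 ethynylmagnesium bromide
Product: 10 (4aS,7R)-8a-ethynyl-4a-methyl-7-(prop-1-en-2-yl)octahydro-2H-chromen-2-one (C8a epimers), via hydroxy ester 9 (not isolated)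
Conditions: HC≡CMgBr (1.5 equiv), THF, −20 °C → rt; aq. NH4Cl
Reagents that add atoms: ethynylmagnesium bromide (8), C#C[Mg]Br
Why: 1,2-Addition of the weakly basic alkynyl Grignard reagent to the ketone should precede attack on the ester, and the tertiary alkoxide then closes the six-membered lactone by transesterification; the C5 configuration is immaterial and any uncyclised 9 converges in step 5.

Step 5
Reactants: 10 lactone
Product: 11 (2S,5R)-1-ethynyl-2-(3-hydroxypropyl)-2-methyl-5-(prop-1-en-2-yl)cyclohexan-1-ol (C1 epimers)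
Conditions: LiBH4, THF, 0 °C → rt
Reagents that add atoms: none
Why: Hydride reduction of the lactone by LiBH4 should give the diol without hydrometalation of the propargylic alkyne.

Step 6
Reactants: 11 diol
Product: 12 (2S,5R)-2-[3-(tert-butyldimethylsilyloxy)propyl]-1-ethynyl-2-methyl-5-(prop-1-en-2-yl)cyclohexan-1-ol
Conditions: TBSCl (1.1 equiv), imidazole, CH2Cl2, 0 °C
Reagents that add atoms: tert-butyldimethylsilyl chloride, CC(C)(C)[Si](C)(C)Cl
Why: Silyl ether formation should occur only at the primary hydroxyl because the tertiary propargylic hydroxyl next to the quaternary carbon is far more hindered.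

Step 7
Reactants: 12 silyl ether
Product: 13 (2S,5R)-2-[3-(tert-butyldimethylsilyloxy)propyl]-1-ethynyl-2-methyl-5-(prop-1-en-2-yl)cyclohexyl methyl carbonate
Conditions: n-BuLi (1.05 equiv), THF, −78 °C; ClCO2Me, −78 → 0 °C
Reagents that add atoms: methyl chloroformate, COC(=O)Cl
Why: The O–H is deprotonated well before the alkyne C–H, and O-acylation of the lithium alkoxide with the chloroformate should give the tertiary propargylic carbonate that serves as leaving group in step 10.

Step 8
Reactants: 13 propargylic carbonate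
Product: 15 (2S,5R)-2-[3-(tert-butyldimethylsilyloxy)propyl]-1-ethynyl-2-methyl-5-(3-oxoprop-1-en-2-yl)cyclohexyl methyl carbonate, via allylic alcohol 14 (not isolated)
Conditions: SeO2 (cat.), t-BuOOH, CH2Cl2, rt; then MnO2, CH2Cl2, rt
Reagents that add atoms: tert-butyl hydroperoxide, CC(C)(C)OO; selenium dioxide (catalytic oxygen relay), O=[Se]=O
Why: SeO2 allylic oxidation (ene reaction then 2,3-shift) of the 1,1-disubstituted alkene should take the methyl group in preference to the ring methine, and MnO2 converges the allylic alcohol on the enal while alkyne, carbonate and silyl ether stay untouched.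

Step 9
Reactants: 15 enal
Product: 17 methyl 2-[(1R,4S)-4-[3-(tert-butyldimethylsilyloxy)propyl]-3-ethynyl-3-(methoxycarbonyloxy)-4-methylcyclohexyl]acrylate, via acrylic acid 16 (not isolated)
Conditions: NaClO2, NaH2PO4, 2-methyl-2-butene, t-BuOH/H2O, 0 °C → rt; then MeI, K2CO3, DMF, rt
Reagents that add atoms: sodium chlorite, [Na+].[O-]Cl=O; iodomethane, CI
Why: Pinnick oxidation with a hypochlorite scavenger should convert the 2-substituted acrolein into the acrylic acid without touching the alkyne, and carboxylate O-alkylation then gives the methyl ester.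

Step 10
Reactants: 17 carbonate acrylate
Product: 18 methyl 2-[(1R,4S)-4-[3-(tert-butyldimethylsilyloxy)propyl]-4-methyl-3-vinylidenecyclohexyl]acrylate
Conditions: Pd2(dba)3·CHCl3 (2.5 mol%), PBu3 (5 mol%), HCO2H, Et3N, THF, rt
Reagents that add atoms: none
Why: Palladium-catalysed formate hydrogenolysis should proceed by SN2' ionisation of the propargylic carbonate by zerovalent palladium to an allenylpalladium formate, decarboxylation and C–H reductive elimination to the 1,1-disubstituted allene, with both C5 epimers converging and the 1:1 palladium to phosphine ratio leaving no free phosphine to add to the acrylate.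

Step 11
Reactants: 18 allene silyl ether
Product: 19 methyl 2-[(1R,4S)-4-(3-hydroxypropyl)-4-methyl-3-vinylidenecyclohexyl]acrylate
Conditions: HF·pyridine, pyridine, THF, 0 °C → rt
Reagents that add atoms: none
Why: Buffered fluoride desilylation should cleave the primary silyl ether under non-basic conditions that neither protonate the allene nor add to the acrylate.

Step 12
Reactants: 19 primary alcohol
Product: 20 methyl 2-[(1R,4S)-4-methyl-4-(3-oxopropyl)-3-vinylidenecyclohexyl]acrylate
Conditions: Dess–Martin periodinane, NaHCO3, CH2Cl2, 0 °C → rt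
Reagents that add atoms: none
Why: Dess–Martin oxidation under buffered conditions should stop at the aldehyde and tolerate both the allene and the acrylate.

Step 13
Reactants: 20 allene aldehyde; 21 hydrogen peroxide
Product: 22 methyl 3α-hydroxy-5α-hydroperoxyeudesma-4(15),11(13)-dien-12-oate
Conditions: anhydrous H2O2 (Et2O solution, 10 equiv), Sc(OTf)3 (20 mol%), MgSO4, Et2O/CH2Cl2, −40 → 0 °C
Reagents that add atoms: hydrogen peroxide (21), OO
Why: Proposed new method: Sc(OTf)3 should activate the C3 aldehyde for attack by the central allene carbon C4 through the C4=C5 π bond, which leaves a tertiary cation at C5 that becomes allylic (C5–C4–C15) as the C4–C5 bond twists, and hydrogen peroxide then collapses on it; the closest known reaction types are Lewis-acid Prins cyclisations of allenes that end by capture of an external nucleophile and Lewis-acid perhydrolysis of tertiary or allylic cations with ethereal hydrogen peroxide. Ring A is closed in a six-membered mode that is exo for the C3=O bond and endo for the C4=C5 bond that is consumed, through a chair-like array. C5 is set by axial entry of the peroxide on the α face, anti to the axial 10β-methyl, which gives the trans-fused decalin. C3 is set in the C–C bond-forming chair, where the scandium-bound oxygen should sit axial (α): there it avoids allylic 1,3-strain with the emerging C15 methylene, meets only one syn-axial hydrogen because C5 is trigonal, and lies syn to the α lobe at C5 so that peroxide held on scandium can be passed on internally, which also favours the 3,5-cis product if ring closure is reversible. The step needs capture at C5 and not at C15 and must spare the aldehyde from oxidation; it relies on the higher positive charge at the dialkyl-substituted C5, the weak nucleophile, low temperature, short contact and water-free peroxide, and the acrylate is inert to these electrophilic conditions.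

Step 14
Reactants: 22 hydroxy hydroperoxide
Product: 23 methyl 5α-(tert-butyldimethylsilylperoxy)-3α-hydroxyeudesma-4(15),11(13)-dien-12-oate
Conditions: TBSCl (1.05 equiv), imidazole, DMF, −20 → 0 °C
Reagents that add atoms: tert-butyldimethylsilyl chloride, CC(C)(C)[Si](C)(C)Cl
Why: O-silylation should select the hydroperoxide O–H, which is more acidic, more nucleophilic and more exposed than the hindered axial C3 hydroxyl, and the silyl peroxide blocks both peroxide acylation and radical allylic peroxide (Schenck) rearrangement.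

Step 15
Reactants: 23 silyl peroxide alcohol; 24 angelic acid
Product: 26 methyl 3α-angeloyloxy-5α-(tert-butyldimethylsilylperoxy)eudesma-4(15),11(13)-dien-12-oate, via mixed anhydride 25 (not isolated)
Conditions: angelic acid, 2,4,6-trichlorobenzoyl chloride, Et3N, PhMe, rt; then 23, PhMe, 70 °C (no DMAP)
Reagents that add atoms: angelic acid (24), C/C=C(/C)C(=O)O
Why: Yamaguchi esterification through the mixed anhydride should acylate the alcohol at the unshielded angeloyl carbonyl, and leaving out a nucleophilic catalyst avoids the addition–elimination pathway that would isomerise the Z ester to the tiglate.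

Step 16
Reactants: 26 silyl peroxide angelate
Product: 27 methyl 3α-angeloyloxy-5α-hydroperoxyeudesma-4(15),11(13)-dien-12-oate (CNP0137897.2)
Conditions: HF·pyridine, pyridine, THF, 0 °C
Reagents that add atoms: none
Why: Fluoride cleavage of the weak Si–OO bond under buffered conditions should free the hydroperoxide without forming the peroxide anion, so neither the acrylate nor the angelate is attacked or isomerised.

Compound list
1 | (R)-(−)-carvone | C=C(C)[C@@H]1CC=C(C)C(=O)C1 | starting material
2 | (5R)-2-methyl-5-(prop-1-en-2-yl)cyclohexan-1-one (dihydrocarvone, C2 epimers) | C=C(C)[C@@H]1CCC(C)C(=O)C1 | intermediate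
3 | (R)-(+)-1-phenylethylamine | C[C@@H](N)c1ccccc1 | starting material
4 | N-[(1R)-1-phenylethyl] imine of 2 | C=C(C)[C@@H]1CCC(C)C(=N[C@H](C)c2ccccc2)C1 | intermediate
5 | methyl acrylate | C=CC(=O)OC | starting material
6 | methyl 3-[(1S,4R)-1-methyl-2-{[(1R)-1-phenylethyl]imino}-4-(prop-1-en-2-yl)cyclohexyl]propanoate (adduct imine) | C=C(C)[C@@H]1CC[C@@](C)(CCC(=O)OC)C(=N[C@H](C)c2ccccc2)C1 | intermediate
7 | methyl 3-[(1S,4R)-1-methyl-2-oxo-4-(prop-1-en-2-yl)cyclohexyl]propanoate | C=C(C)[C@@H]1CC[C@@](C)(CCC(=O)OC)C(=O)C1 | intermediate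
8 | ethynylmagnesium bromide | C#C[Mg]Br | starting material
9 | methyl 3-[(1S,4R)-2-ethynyl-2-hydroxy-1-methyl-4-(prop-1-en-2-yl)cyclohexyl]propanoate (C2 epimers, formed as its bromomagnesium alkoxide) | C=C(C)[C@@H]1CC[C@@](C)(CCC(=O)OC)C(O)(C#C)C1 | intermediate
10 | (4aS,7R)-8a-ethynyl-4a-methyl-7-(prop-1-en-2-yl)octahydro-2H-chromen-2-one (C8a epimers) | C=C(C)[C@@H]1CC[C@@]2(C)CCC(=O)OC2(C#C)C1 | intermediate
11 | (2S,5R)-1-ethynyl-2-(3-hydroxypropyl)-2-methyl-5-(prop-1-en-2-yl)cyclohexan-1-ol (C1 epimers) | C=C(C)[C@@H]1CC[C@@](C)(CCCO)C(O)(C#C)C1 | intermediate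
12 | (2S,5R)-2-[3-(tert-butyldimethylsilyloxy)propyl]-1-ethynyl-2-methyl-5-(prop-1-en-2-yl)cyclohexan-1-ol | C=C(C)[C@@H]1CC[C@@](C)(CCCO[Si](C)(C)C(C)(C)C)C(O)(C#C)C1 | intermediate
13 | (2S,5R)-2-[3-(tert-butyldimethylsilyloxy)propyl]-1-ethynyl-2-methyl-5-(prop-1-en-2-yl)cyclohexyl methyl carbonate | C=C(C)[C@@H]1CC[C@@](C)(CCCO[Si](C)(C)C(C)(C)C)C(OC(=O)OC)(C#C)C1 | intermediate
14 | (2S,5R)-2-[3-(tert-butyldimethylsilyloxy)propyl]-1-ethynyl-5-(3-hydroxyprop-1-en-2-yl)-2-methylcyclohexyl methyl carbonate | C=C(CO)[C@@H]1CC[C@@](C)(CCCO[Si](C)(C)C(C)(C)C)C(OC(=O)OC)(C#C)C1 | intermediate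
15 | (2S,5R)-2-[3-(tert-butyldimethylsilyloxy)propyl]-1-ethynyl-2-methyl-5-(3-oxoprop-1-en-2-yl)cyclohexyl methyl carbonate | C=C(C=O)[C@@H]1CC[C@@](C)(CCCO[Si](C)(C)C(C)(C)C)C(OC(=O)OC)(C#C)C1 | intermediate
16 | 2-[(1R,4S)-4-[3-(tert-butyldimethylsilyloxy)propyl]-3-ethynyl-3-(methoxycarbonyloxy)-4-methylcyclohexyl]acrylic acid | C=C(C(=O)O)[C@@H]1CC[C@@](C)(CCCO[Si](C)(C)C(C)(C)C)C(OC(=O)OC)(C#C)C1 | intermediate
17 | methyl 2-[(1R,4S)-4-[3-(tert-butyldimethylsilyloxy)propyl]-3-ethynyl-3-(methoxycarbonyloxy)-4-methylcyclohexyl]acrylate | C=C(C(=O)OC)[C@@H]1CC[C@@](C)(CCCO[Si](C)(C)C(C)(C)C)C(OC(=O)OC)(C#C)C1 | intermediate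
18 | methyl 2-[(1R,4S)-4-[3-(tert-butyldimethylsilyloxy)propyl]-4-methyl-3-vinylidenecyclohexyl]acrylate | C=C(C(=O)OC)[C@@H]1CC[C@@](C)(CCCO[Si](C)(C)C(C)(C)C)C(=C=C)C1 | intermediate
19 | methyl 2-[(1R,4S)-4-(3-hydroxypropyl)-4-methyl-3-vinylidenecyclohexyl]acrylate | C=C(C(=O)OC)[C@@H]1CC[C@@](C)(CCCO)C(=C=C)C1 | intermediate
20 | methyl 2-[(1R,4S)-4-methyl-4-(3-oxopropyl)-3-vinylidenecyclohexyl]acrylate | C=C(C(=O)OC)[C@@H]1CC[C@@](C)(CCC=O)C(=C=C)C1 | intermediate
21 | hydrogen peroxide | OO | starting material
22 | methyl 3α-hydroxy-5α-hydroperoxyeudesma-4(15),11(13)-dien-12-oate | C=C(C(=O)OC)[C@@H]1CC[C@@]2(C)CC[C@@H](O)C(=C)[C@]2(OO)C1 | intermediate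
23 | methyl 5α-(tert-butyldimethylsilylperoxy)-3α-hydroxyeudesma-4(15),11(13)-dien-12-oate | C=C(C(=O)OC)[C@@H]1CC[C@@]2(C)CC[C@@H](O)C(=C)[C@]2(OO[Si](C)(C)C(C)(C)C)C1 | intermediate
24 | angelic acid | C/C=C(/C)C(=O)O | starting material
25 | angelic 2,4,6-trichlorobenzoic anhydride | C/C=C(/C)C(=O)OC(=O)c1c(Cl)cc(Cl)cc1Cl | intermediate
26 | methyl 3α-angeloyloxy-5α-(tert-butyldimethylsilylperoxy)eudesma-4(15),11(13)-dien-12-oate | C=C(C(=O)OC)[C@@H]1CC[C@@]2(C)CC[C@@H](OC(=O)/C(C)=C\C)C(=C)[C@]2(OO[Si](C)(C)C(C)(C)C)C1 | intermediate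
27 | methyl 3α-angeloyloxy-5α-hydroperoxyeudesma-4(15),11(13)-dien-12-oate (CNP0137897.2) | C=C(C(=O)OC)[C@@H]1CC[C@@]2(C)CC[C@@H](OC(=O)/C(C)=C\C)C(=C)[C@]2(OO)C1 | target

Total step count: 16. Longest linear sequence: 16 steps (1 to 27).

Steps most likely to fail

Step 13 (proposed new method). The aldehyde may be oxidised through its perhydrate, peroxide may be captured at C15 or delivered from the perhydrate oxygen, the cation may lose a proton, or the ring may close with the C3 oxygen equatorial. The fallback builds ring A by annulation and brings in the peroxide by a singlet-oxygen ene reaction; it sets out from imine 4 and comes back at 22.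
- Imine 4 is added to pent-1-en-3-one to give the adduct imine F1, which aqueous AcOH hydrolyses to (2S,5R)-2-methyl-2-(3-oxopentyl)-5-(prop-1-en-2-yl)cyclohexan-1-one F2.
- NaOMe in MeOH closes F2 by aldol condensation to (+)-α-cyperone F3.
- The isopropenyl group is oxidised as in steps 8 and 9: SeO2/t-BuOOH to the allylic alcohol 12-hydroxy-α-cyperone F4, MnO2 to the enal F5, NaClO2 to the acid F6, and MeI/K2CO3 to methyl 3-oxoeudesma-4,11(13)-dien-12-oate F7.
- Luche reduction (NaBH4, CeCl3·7H2O, MeOH, −78 °C) should deliver hydride axially, anti to the 10β-methyl, and give methyl 3β-hydroxyeudesma-4,11(13)-dien-12-oate F8.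
- Mitsunobu inversion with 4-nitrobenzoic acid, PPh3 and DIAD should give the 3α-(4-nitrobenzoate) F9, and brief K2CO3/MeOH at 0 °C frees methyl 3α-hydroxyeudesma-4,11(13)-dien-12-oate F10.
- Photooxygenation (O2, tetraphenylporphyrin, visible light, CH2Cl2, −20 °C) then effects the Schenck ene reaction. Singlet oxygen, steered to the α face by the 3α-hydroxyl and by the 10β-methyl, should bond to C5 and take hydrogen from C15, which gives 22.

Step 15. Acylation of the hindered axial allylic alcohol may stall, the activated angeloyl unit may isomerise from Z to E, the silyl group may migrate from the peroxide to the syn-axial hydroxyl, or the peroxide may be lost on heating. The fallback builds the Z alkene on the ester; it sets out from 23 and comes back at 26.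
- 23 is esterified at 0 °C with 2-[bis(2,2,2-trifluoroethoxy)phosphoryl]propanoic acid (DCC, cat. DMAP, CH2Cl2) to give the 3α-phosphonopropanoate F11.
- Still–Gennari olefination of F11 with acetaldehyde (KN(SiMe3)2, 18-crown-6, THF, −78 °C) should form the (Z)-2-methylbut-2-enoate directly and so give 26.

Step 3. Facial selectivity may erode because the auxiliary works against the ring's own preference for attack syn to the isopropenyl group, and addition to the weakly electrophilic acrylate may be slow. The fallback replaces auxiliary control by substrate control through a temporary cyclopropane; it sets out from 2 and comes back at 7.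
- HBr in AcOH adds to the isopropenyl group of 2 to give the tertiary bromide (5R)-5-(2-bromopropan-2-yl)-2-methylcyclohexan-1-one F12.
- KOH in MeOH closes the cyclopropane by intramolecular enolate alkylation to give 2-carone F13.
- Michael addition of F13 to methyl acrylate (t-BuOK cat., t-BuOH) can occur only at the methyl-bearing α-carbon and should come anti to the gem-dimethylcyclopropane, giving the carone propanoate F14 with the chain trans to the future isopropenyl group.
- Dry HCl in AcOH opens the cyclopropyl ketone to the tertiary chloride F15, and NaOAc in hot AcOH removes HCl to restore the isopropenyl group and give 7.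

Further compounds
F1 | step 13 | N-[(1R)-1-phenylethyl] imine of (2S,5R)-2-methyl-2-(3-oxopentyl)-5-(prop-1-en-2-yl)cyclohexan-1-one | C=C(C)[C@@H]1CC[C@@](C)(CCC(=O)CC)C(=N[C@H](C)c2ccccc2)C1
F2 | step 13 | (2S,5R)-2-methyl-2-(3-oxopentyl)-5-(prop-1-en-2-yl)cyclohexan-1-one | C=C(C)[C@@H]1CC[C@@](C)(CCC(=O)CC)C(=O)C1
F3 | step 13 | (+)-α-cyperone, (4aS,7R)-1,4a-dimethyl-7-(prop-1-en-2-yl)-4,4a,5,6,7,8-hexahydronaphthalen-2(3H)-one | C=C(C)[C@@H]1CC[C@@]2(C)CCC(=O)C(C)=C2C1
F4 | step 13 | 12-hydroxy-α-cyperone (12-hydroxyeudesma-4,11(13)-dien-3-one) | C=C(CO)[C@@H]1CC[C@@]2(C)CCC(=O)C(C)=C2C1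
F5 | step 13 | 3-oxoeudesma-4,11(13)-dien-12-al | C=C(C=O)[C@@H]1CC[C@@]2(C)CCC(=O)C(C)=C2C1
F6 | step 13 | 3-oxoeudesma-4,11(13)-dien-12-oic acid | C=C(C(=O)O)[C@@H]1CC[C@@]2(C)CCC(=O)C(C)=C2C1
F7 | step 13 | methyl 3-oxoeudesma-4,11(13)-dien-12-oate | C=C(C(=O)OC)[C@@H]1CC[C@@]2(C)CCC(=O)C(C)=C2C1
F8 | step 13 | methyl 3β-hydroxyeudesma-4,11(13)-dien-12-oate | C=C(C(=O)OC)[C@@H]1CC[C@@]2(C)CC[C@H](O)C(C)=C2C1
F9 | step 13 | methyl 3α-(4-nitrobenzoyloxy)eudesma-4,11(13)-dien-12-oate | C=C(C(=O)OC)[C@@H]1CC[C@@]2(C)CC[C@@H](OC(=O)c3ccc(cc3)[N+](=O)[O-])C(C)=C2C1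
F10 | step 13 | methyl 3α-hydroxyeudesma-4,11(13)-dien-12-oate | C=C(C(=O)OC)[C@@H]1CC[C@@]2(C)CC[C@@H](O)C(C)=C2C1
F11 | step 15 | methyl 3α-{2-[bis(2,2,2-trifluoroethoxy)phosphoryl]propanoyloxy}-5α-(tert-butyldimethylsilylperoxy)eudesma-4(15),11(13)-dien-12-oate | C=C(C(=O)OC)[C@@H]1CC[C@@]2(C)CC[C@@H](OC(=O)C(C)P(=O)(OCC(F)(F)F)OCC(F)(F)F)C(=C)[C@]2(OO[Si](C)(C)C(C)(C)C)C1
F12 | step 3 | (5R)-5-(2-bromopropan-2-yl)-2-methylcyclohexan-1-one | CC(C)(Br)[C@@H]1CCC(C)C(=O)C1
F13 | step 3 | 2-carone, 3,7,7-trimethylbicyclo[4.1.0]heptan-2-one (cis-fused, cyclopropane on the former isopropenyl face) | CC1(C)[C@@H]2CCC(C)C(=O)[C@H]12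
F14 | step 3 | methyl 3-(3,7,7-trimethyl-2-oxobicyclo[4.1.0]heptan-3-yl)propanoate (chain anti to the cyclopropane) | CC1(C)[C@@H]2CC[C@@](C)(CCC(=O)OC)C(=O)[C@H]12
F15 | step 3 | methyl 3-[(1S,4R)-4-(2-chloropropan-2-yl)-1-methyl-2-oxocyclohexyl]propanoate | CC(C)(Cl)[C@@H]1CC[C@@](C)(CCC(=O)OC)C(=O)C1
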